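**Plan**
- Retrosynthesis: the 4-hydroxy-3-methylfuran-2(5H)-one ring (O1, C2, C3, C4, C5) is opened at C2–C3 and C4–C5 in one formal (3+2) transform. The C5–O1–C2(=O) unit becomes an O-alkyl N,N-diisopropylcarbamate and the C3(Me)=C4(OH) enol becomes methylketene.
- Enabling feature: C5 is an sp3 C–H bound to O1, and O1 carries the C2 carbonyl. That is the dipole-stabilised α-oxy carbanion site of a carbamate, and C4 is a carbonyl-level carbon next to the enolisable C3.
- The side chain is then cut back: homoallylic alcohol ⇐ 1,3-diene (hydroboration) ⇐ enal (Wittig, adds C5) ⇐ E-methyl oxidation of the furyl triene ⇐ furan-3-ylmethyl Grignard + (2E,6E)-farnesyl bromide.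
- Forward: the chain is joined first, extended by one carbon, converted to the carbamate, and the ring is formed last.
- Stereochemistry: two E-olefins come from farnesyl bromide and the third from the E-selective SeO2 oxidation. C5 (R) comes from (−)-sparteine-mediated removal of the pro-S proton and acylation with retention.

Key step: step 9

Remark: (−)-sparteine/s-BuLi is taken to remove the pro-S proton of the OCH2 group and the lithio species to be acylated with retention, as is general for O-alkyl N,N-diisopropylcarbamates; this maps onto (5R).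

Step 1
Reactants: 1 furan-3-ylmethanol
Product: 2 3-(chloromethyl)furan
Conditions: SOCl2, pyridine, Et2O, 0 °C; used cold without storage
Reagents that add atoms: thionyl chloride, ClS(Cl)=O
Why: Chlorodehydroxylation of a primary alcohol via its chlorosulfite is standard, and pyridine buffers the HCl that would otherwise degrade the furan.

Step 2
Reactants: 2 3-(chloromethyl)furan; 3 (2E,6E)-farnesyl bromide
Product: 5 3-[(3E,7E)-4,8,12-trimethyltrideca-3,7,11-trien-1-yl]furan, via (furan-3-ylmethyl)magnesium chloride 4 (not isolated)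
Conditions: Mg, THF, 0 °C → rt; then 3, Li2CuCl4 (3 mol %), THF, 0 °C
Reagents that add atoms: none
Why: Copper-catalysed Grignard cross-coupling at the primary carbon of the allylic bromide (α-attack) is the classical entry to 3-(polyprenylmethyl)furans and should leave the two E-olefins untouched.

Step 3
Reactants: 5 3-[(3E,7E)-4,8,12-trimethyltrideca-3,7,11-trien-1-yl]furan
Product: 6 (2E,6E,10E)-13-(furan-3-yl)-2,6,10-trimethyltrideca-2,6,10-trien-1-ol
Conditions: SeO2 (0.3 equiv), t-BuOOH (2.5 equiv), salicylic acid (0.1 equiv), CH2Cl2, 0 °C → rt; stopped at partial conversion, 5 recycled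
Reagents that add atoms: selenium dioxide (catalytic oxygen carrier), O=[Se]=O; tert-butyl hydroperoxide (terminal oxidant), CC(C)(C)OO
Why: Catalytic SeO2 allylic oxidation (ene reaction, then [2,3]-sigmatropic shift) should attack the least hindered terminal isopropylidene group at its E-methyl group, which fixes the E geometry of the future C7=C8 bond.

Step 4
Reactants: 6 (2E,6E,10E)-13-(furan-3-yl)-2,6,10-trimethyltrideca-2,6,10-trien-1-ol
Product: 7 (2E,6E,10E)-13-(furan-3-yl)-2,6,10-trimethyltrideca-2,6,10-trienal
Conditions: activated MnO2 (excess), CH2Cl2, rt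
Reagents that add atoms: none
Why: MnO2 oxidation is selective for allylic alcohols and should give the enal without touching the isolated olefins or the furan and without E/Z isomerisation.

Step 5
Reactants: 7 (2E,6E,10E)-13-(furan-3-yl)-2,6,10-trimethyltrideca-2,6,10-trienal
Product: 8 3-[(3E,7E,11E)-4,8,12-trimethyltetradeca-3,7,11,13-tetraen-1-yl]furan
Conditions: Ph3PCH3Br, KOtBu, THF, 0 °C → rt
Reagents that add atoms: methyltriphenylphosphonium bromide (as its ylide), C[P+](c1ccccc1)(c1ccccc1)c1ccccc1.[Br-]
Why: Wittig methylenation of the α-methyl enal with the non-stabilised ylide adds the carbon that becomes C5 and gives the 2-substituted 1,3-diene with no stereochemical issue.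

Step 6
Reactants: 8 3-[(3E,7E,11E)-4,8,12-trimethyltetradeca-3,7,11,13-tetraen-1-yl]furan
Product: 10 (3E,7E,11E)-14-(furan-3-yl)-3,7,11-trimethyltetradeca-3,7,11-trien-1-ol, via B-alkyl-9-BBN adduct 9 (not isolated)
Conditions: 9-BBN (1.2 equiv), THF, 0 °C → rt; then 3 M NaOH, 30% H2O2, 0 °C
Reagents that add atoms: hydrogen peroxide, OO
Why: Hydroboration–oxidation with the bulky 9-BBN should be selective for the terminal monosubstituted C=C of the diene (anti-Markovnikov), leaving the trisubstituted olefins and the furan alone and giving the homoallylic primary alcohol.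

Step 7
Reactants: 10 (3E,7E,11E)-14-(furan-3-yl)-3,7,11-trimethyltetradeca-3,7,11-trien-1-ol; 11 N,N-diisopropylcarbamoyl chloride
Product: 12 (3E,7E,11E)-14-(furan-3-yl)-3,7,11-trimethyltetradeca-3,7,11-trien-1-yl N,N-diisopropylcarbamate
Conditions: 11 (1.3 equiv), Et3N (1.5 equiv), CH2Cl2, reflux
Reagents that add atoms: none
Why: O-Carbamoylation of the primary alcohol installs the hindered carbamate that serves as directing group for α-lithiation and as the C2 carbonyl of the ring.

Step 8
Reactants: 13 propionic anhydride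
Product: 14 methylketene (prop-1-en-1-one)
Conditions: flash vacuum pyrolysis, quartz tube, 500–550 °C, ca. 1 mbar; condensed at −196 °C, taken up in THF at −78 °C, titrated and used at once
Reagents that add atoms: none
Why: Thermal gas-phase elimination of propionic acid from the anhydride is the established source of monomeric methylketene, and cold dilute handling suppresses its dimerisation.

Step 9
Reactants: 12 (3E,7E,11E)-14-(furan-3-yl)-3,7,11-trimethyltetradeca-3,7,11-trien-1-yl N,N-diisopropylcarbamate; 14 methylketene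
Product: 18 (5R)-5-[(2E,6E,10E)-13-(furan-3-yl)-2,6,10-trimethyltrideca-2,6,10-trien-1-yl]-4-hydroxy-3-methylfuran-2(5H)-one, via (S)-α-lithio carbamate 15 (not isolated), via lithium Z-enolate 16 (not isolated), via cyclic lithium hemiorthoamide 17 (not isolated)
Conditions: (−)-sparteine (1.3 equiv), s-BuLi (1.2 equiv), Et2O, −78 °C, 5 h; 14 (1.1 equiv in THF, slow addition), −78 °C; −78 → 0 °C; inverse quench into 1 M HCl/THF, 0 °C → rt
Reagents that add atoms: none
Why: Proposed new method: s-BuLi·(−)-sparteine, pre-complexed to the carbamate C=O, removes the pro-S proton of the OCH2 group to give the configurationally stable (S)-lithio carbamate 15, which adds with retention to the central carbon of methylketene (C4–C5 bond) and so gives the Z-enolate 16 directly; on warming, the enolate carbon C3 attacks the carbamate carbonyl (C2–C3 bond) to give the cyclic adduct 17, and the acidic quench N-protonates it, expels diisopropylamine and leaves the enolised β-keto lactone. The closest known reaction types are the sparteine-mediated lithiation–acylation of O-alkyl N,N-diisopropylcarbamates, the addition of organolithiums to ketenes to give enolates, the anionic O→C carbamoyl transfer of aryl carbamates and the Claisen-type closure of α-acyloxy ketone enolates to furan-3(2H)-ones; new is their union in a formal (3+2) annulation with an O-alkyl carbamate as the acyl acceptor. The furanone ring closes in the 5-(enolendo)-exo-trig mode, the same mode as the Dieckmann closure that is routine for tetronic acids. C5, the only stereocentre, is fixed by the chiral diamine at the deprotonation and carried through with retention; because the ketene gives the C3 enolate directly, C5 is never α to a free ketone and should not epimerise by enolisation. The step needs α-oxygen lithiation in preference to furan C-2 and allylic C–H (complex-induced proximity at −78 °C in Et2O, s-BuLi limited to 1.2 equiv), C-acylation in preference to proton transfer from the ketene (slow addition of cold dilute ketene to the carbanion), and C–N rather than ring C–O cleavage of 17 (cold acidic quench, under which a hemiorthoamide loses the protonated amine).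

**Compound list**
1 | furan-3-ylmethanol | OCc1ccoc1 | starting material
2 | 3-(chloromethyl)furan | ClCc1ccoc1 | intermediate
3 | (2E,6E)-farnesyl bromide | CC(C)=CCC/C(C)=C/CC/C(C)=C/CBr | starting material
4 | (furan-3-ylmethyl)magnesium chloride | Cl[Mg]Cc1ccoc1 | intermediate
5 | 3-[(3E,7E)-4,8,12-trimethyltrideca-3,7,11-trien-1-yl]furan | CC(C)=CCC/C(C)=C/CC/C(C)=C/CCc1ccoc1 | intermediate
6 | (2E,6E,10E)-13-(furan-3-yl)-2,6,10-trimethyltrideca-2,6,10-trien-1-ol | OC/C(C)=C/CC/C(C)=C/CC/C(C)=C/CCc1ccoc1 | intermediate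
7 | (2E,6E,10E)-13-(furan-3-yl)-2,6,10-trimethyltrideca-2,6,10-trienal | O=C/C(C)=C/CC/C(C)=C/CC/C(C)=C/CCc1ccoc1 | intermediate
8 | 3-[(3E,7E,11E)-4,8,12-trimethyltetradeca-3,7,11,13-tetraen-1-yl]furan | C=C/C(C)=C/CC/C(C)=C/CC/C(C)=C/CCc1ccoc1 | intermediate
9 | 9-[(3E,7E,11E)-14-(furan-3-yl)-3,7,11-trimethyltetradeca-3,7,11-trien-1-yl]-9-borabicyclo[3.3.1]nonane | C1CC2CCCC(C1)B2CC/C(C)=C/CC/C(C)=C/CC/C(C)=C/CCc3ccoc3 | intermediate
10 | (3E,7E,11E)-14-(furan-3-yl)-3,7,11-trimethyltetradeca-3,7,11-trien-1-ol | OCC/C(C)=C/CC/C(C)=C/CC/C(C)=C/CCc1ccoc1 | intermediate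
11 | N,N-diisopropylcarbamoyl chloride | CC(C)N(C(C)C)C(Cl)=O | starting material
12 | (3E,7E,11E)-14-(furan-3-yl)-3,7,11-trimethyltetradeca-3,7,11-trien-1-yl N,N-diisopropylcarbamate | CC(C)N(C(C)C)C(=O)OCC/C(C)=C/CC/C(C)=C/CC/C(C)=C/CCc1ccoc1 | intermediate
13 | propionic anhydride | CCC(=O)OC(=O)CC | starting material
14 | methylketene (prop-1-en-1-one) | CC=C=O | intermediate
15 | (S)-α-lithio carbamate (sparteine complex): [(1S,3E,7E,11E)-1-(diisopropylcarbamoyloxy)-14-(furan-3-yl)-3,7,11-trimethyltetradeca-3,7,11-trien-1-yl]lithium | [Li][C@@H](C/C(C)=C/CC/C(C)=C/CC/C(C)=C/CCc1ccoc1)OC(=O)N(C(C)C)C(C)C | intermediate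
16 | lithium Z-enolate of the (R)-α-(diisopropylcarbamoyloxy) ethyl ketone: lithium (2Z,4R,6E,10E,14E)-4-(diisopropylcarbamoyloxy)-17-(furan-3-yl)-6,10,14-trimethylheptadeca-2,6,10,14-tetraen-3-olate | [Li]O/C(=C\C)[C@@H](C/C(C)=C/CC/C(C)=C/CC/C(C)=C/CCc1ccoc1)OC(=O)N(C(C)C)C(C)C | intermediate
17 | cyclic lithium hemiorthoamide: lithium (5R)-2-(diisopropylamino)-5-[(2E,6E,10E)-13-(furan-3-yl)-2,6,10-trimethyltrideca-2,6,10-trien-1-yl]-3-methyl-4-oxotetrahydrofuran-2-olate (C2 and C3 as mixtures) | CC1C(=O)[C@@H](C/C(C)=C/CC/C(C)=C/CC/C(C)=C/CCc2ccoc2)OC1(O[Li])N(C(C)C)C(C)C | intermediate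
18 | (5R)-5-[(2E,6E,10E)-13-(furan-3-yl)-2,6,10-trimethyltrideca-2,6,10-trien-1-yl]-4-hydroxy-3-methylfuran-2(5H)-one | CC1=C(O)[C@@H](C/C(C)=C/CC/C(C)=C/CC/C(C)=C/CCc2ccoc2)OC1=O | target

**Step count and risks**
Total steps: 9. Longest linear sequence: 8 (steps 1–7 and 9; step 8 is a one-step side branch).

Steps most likely to fail:

1. Step 9 (Proposed new method). Three processes may defeat it. Lithiation may occur at furan C-2 in competition with the carbamate-directed deprotonation. The carbanion may take a proton from the ketene, or the product enolate may oligomerise the ketene, instead of clean C-acylation. The cyclic adduct may open at the ring C–O bond (O→C carbamoyl shift) to an open-chain hydroxy keto amide that does not relactonise under mild acid.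
Fallback (known chemistry; C5–C6 is made by auxiliary-controlled alkylation and the ring by Dieckmann condensation): it sets out from 6 and returns at 18. PBr3 (Et2O, 0 °C) should convert 6 into 3-[(3E,7E,11E)-13-bromo-4,8,12-trimethyltrideca-3,7,11-trien-1-yl]furan F1. The glycolate imide (S)-4-benzyl-3-{[(4-methoxybenzyl)oxy]acetyl}oxazolidin-2-one F2 is made from (S)-4-benzyloxazolidin-2-one, n-BuLi and (4-methoxybenzyloxy)acetyl chloride. Its sodium enolate (NaHMDS, THF, −78 °C) should be alkylated by F1 on the face away from the benzyl group to give (S)-4-benzyl-3-[(2R,4E,8E,12E)-15-(furan-3-yl)-2-[(4-methoxybenzyl)oxy]-4,8,12-trimethylpentadeca-4,8,12-trienoyl]oxazolidin-2-one F3. NaOMe/MeOH (0 °C) should give methyl (2R,4E,8E,12E)-15-(furan-3-yl)-2-[(4-methoxybenzyl)oxy]-4,8,12-trimethylpentadeca-4,8,12-trienoate F4. Buffered DDQ (CH2Cl2/pH 7 buffer) should give methyl (2R,4E,8E,12E)-15-(furan-3-yl)-2-hydroxy-4,8,12-trimethylpentadeca-4,8,12-trienoate F5. Propionyl chloride/pyridine should give methyl (2R,4E,8E,12E)-15-(furan-3-yl)-4,8,12-trimethyl-2-(propanoyloxy)pentadeca-4,8,12-trienoate F6. LiHMDS (THF, −78 → 0 °C) should then close the ring by Dieckmann condensation to 18.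

2. Step 3. The oxidation may run on to the enal, attack the internal trisubstituted olefins, or degrade the electron-rich furan oxidatively.
Fallback: it sets out from 5 and returns at 7, bypassing 6. Cross-metathesis of 5 with excess methacrolein (phosphine-free second-generation ruthenium benzylidene catalyst, CH2Cl2, 40 °C) should exchange the terminal isopropylidene group for the E-configured 2-methyl enal terminus. The internal trisubstituted olefins should react much more slowly. No new compound is made.

3. Step 2. The ambident furylmethyl nucleophile may couple through ring carbon C-2, the allylic bromide may be attacked in the SN2′ sense, and homocoupling may compete.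
Fallback: it sets out from 3 and 2 and returns at 5. Sodium benzenesulfinate (DMF, rt) should convert 3 into {[(2E,6E)-3,7,11-trimethyldodeca-2,6,10-trien-1-yl]sulfonyl}benzene F7. Its α-lithio anion (n-BuLi, THF, −78 °C) should be alkylated by 2 to give 3-[(3E,7E)-4,8,12-trimethyl-2-(phenylsulfonyl)trideca-3,7,11-trien-1-yl]furan F8. Reductive desulfonylation (PdCl2(dppp) cat., LiBHEt3, THF, 0 °C) should give 5.

**Further compounds**
F1 | step 9 | 3-[(3E,7E,11E)-13-bromo-4,8,12-trimethyltrideca-3,7,11-trien-1-yl]furan | BrC/C(C)=C/CC/C(C)=C/CC/C(C)=C/CCc1ccoc1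
F2 | step 9 | (S)-4-benzyl-3-{[(4-methoxybenzyl)oxy]acetyl}oxazolidin-2-one | O=C1OC[C@H](Cc2ccccc2)N1C(=O)COCc3ccc(OC)cc3
F3 | step 9 | (S)-4-benzyl-3-[(2R,4E,8E,12E)-15-(furan-3-yl)-2-[(4-methoxybenzyl)oxy]-4,8,12-trimethylpentadeca-4,8,12-trienoyl]oxazolidin-2-one | O=C1OC[C@H](Cc2ccccc2)N1C(=O)[C@H](OCc3ccc(OC)cc3)C/C(C)=C/CC/C(C)=C/CC/C(C)=C/CCc4ccoc4
F4 | step 9 | methyl (2R,4E,8E,12E)-15-(furan-3-yl)-2-[(4-methoxybenzyl)oxy]-4,8,12-trimethylpentadeca-4,8,12-trienoate | COC(=O)[C@H](OCc1ccc(OC)cc1)C/C(C)=C/CC/C(C)=C/CC/C(C)=C/CCc2ccoc2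
F5 | step 9 | methyl (2R,4E,8E,12E)-15-(furan-3-yl)-2-hydroxy-4,8,12-trimethylpentadeca-4,8,12-trienoate | COC(=O)[C@H](O)C/C(C)=C/CC/C(C)=C/CC/C(C)=C/CCc1ccoc1
F6 | step 9 | methyl (2R,4E,8E,12E)-15-(furan-3-yl)-4,8,12-trimethyl-2-(propanoyloxy)pentadeca-4,8,12-trienoate | COC(=O)[C@H](OC(=O)CC)C/C(C)=C/CC/C(C)=C/CC/C(C)=C/CCc1ccoc1
F0 | step 3 | none | none
F7 | step 2 | {[(2E,6E)-3,7,11-trimethyldodeca-2,6,10-trien-1-yl]sulfonyl}benzene | CC(C)=CCC/C(C)=C/CC/C(C)=C/CS(=O)(=O)c1ccccc1
F8 | step 2 | 3-[(3E,7E)-4,8,12-trimethyl-2-(phenylsulfonyl)trideca-3,7,11-trien-1-yl]furan | CC(C)=CCC/C(C)=C/CC/C(C)=C/C(Cc1ccoc1)S(=O)(=O)c2ccccc2
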